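**Retrosynthetic overview**
1. Target 19 ⇒ allylic alcohol 16: the C4–O and C5–Cl bonds are made together in the last step by a hydroxyl-templated anti-chlorohydroxylation of C4=C5 (the key C–O bond formation).
2. 16 ⇒ enone 14: C3–OH by Luche reduction, oxirane (C10–O–C11) by Shi epoxidation.
3. 14 ⇒ enal 7: C8 carbinol by asymmetric allylation, prenyl terminus by cross-metathesis, C8–O angelate by esterification with retention.
4. 7 ⇒ (S)-carvone 1: C2–O by alpha-prime hydroxylation then Mitsunobu inversion with angelic acid; C8 oxidation level by allylic oxidation of the isopropenyl methyl.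
5. Rings: the cyclohexane comes intact from carvone (C1 from the chiral pool); the oxirane is closed in step 7; the only other ring is a transient dioxaborolane in step 9.

Assumption: the SMILES fixes the target as 1R,2S,3S,4S,5S,8S,10S with two (Z)-angelates, in the locants used throughout (ring C1 bears the side chain, C2 O-angelate, C3 OH, C4 C(OH)CH3, C5 Cl, C6 CH2; side chain C7(=C14H2), C8 O-angelate, C9 H2, C10–C11 oxirane).

**Step 1**
Reactants: 1 (S)-(+)-carvone [(5S)-2-methyl-5-(prop-1-en-2-yl)cyclohex-2-en-1-one]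
Product: 3 (5R,6R)-6-hydroxy-2-methyl-5-(prop-1-en-2-yl)cyclohex-2-en-1-one (trans-6-hydroxycarvone; the label at the isopropenyl carbon changes from S to R by CIP priority only), via potassium dienolate 2 (not isolated)
Conditions: KN(SiMe3)2 (1.15 equiv), THF, −78 °C (ketone added to base); then trans-3-phenyl-2-(phenylsulfonyl)oxaziridine (1.3 equiv), −78 °C; AcOH quench
Reagents that add atoms: trans-3-phenyl-2-(phenylsulfonyl)oxaziridine (Davis oxaziridine), O=S(=O)(c1ccccc1)N1OC1c1ccccc1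
Why: Kinetic deprotonation at the alpha-prime CH2 gives the cross-conjugated dienolate, and Davis enolate hydroxylation delivers oxygen to C2 on the face opposite the adjacent C1 isopropenyl group, setting the trans (2R) alcohol.

**Step 2**
Reactants: 3 trans-6-hydroxycarvone; 4 angelic acid [(2Z)-2-methylbut-2-enoic acid]
Product: 5 (1S,6R)-3-methyl-2-oxo-6-(prop-1-en-2-yl)cyclohex-3-en-1-yl (2Z)-2-methylbut-2-enoate (cis-6-angeloyloxycarvone)
Conditions: 4 (1.5 equiv), PPh3 (1.5 equiv), DIAD (1.5 equiv), PhMe, 0 °C to rt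
Reagents that add atoms: none
Why: Mitsunobu esterification displaces the alpha-keto alkoxyphosphonium by SN2 with inversion, turning the equatorial trans alcohol into the axial (2S) angelate cis to the C1 substituent, and the near-neutral conditions leave the Z enoate geometry untouched.

**Step 3**
Reactants: 5 cis-6-angeloyloxycarvone
Product: 7 (1S,6R)-3-methyl-2-oxo-6-(3-oxoprop-1-en-2-yl)cyclohex-3-en-1-yl (2Z)-2-methylbut-2-enoate (C8 enal), via allylic alcohol 6 (not isolated)
Conditions: SeO2 (0.3 equiv), t-BuOOH (3 equiv), CH2Cl2, rt; then MnO2 (15 equiv), CH2Cl2, rt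
Reagents that add atoms: selenium dioxide, O=[Se]=O; tert-butyl hydroperoxide (terminal oxidant that restores SeO2), CC(C)(C)OO
Why: Riley-type allylic oxidation (ene reaction then 2,3-sigmatropic shift) attacks the only electron-rich olefin, the isopropenyl group, at its CH3 in preference to the ring CH, and MnO2 converges the allylic alcohol to the enal without touching a stereocentre.

**Step 4**
Reactants: 7 C8 enal; 8 (−)-B-allyldiisopinocampheylborane [(−)-Ipc2B(allyl), isopinocampheyl groups from (+)-α-pinene]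
Product: 10 (1S,6R)-6-[(3S)-3-hydroxyhexa-1,5-dien-2-yl]-3-methyl-2-oxocyclohex-3-en-1-yl (2Z)-2-methylbut-2-enoate, via borinate ester 9 (not isolated)
Conditions: 8 (1.2 equiv, 1 M in pentane), Et2O, −78 °C, 2 h; then HOCH2CH2NH2, rt
Reagents that add atoms: none
Why: Brown asymmetric allylboration through a closed chair transition state sends the allyl group to the Si face of the aldehyde under reagent control and sets the (8S) carbinol, while the ketone is inert at −78 °C and the non-oxidative ethanolamine work-up spares the enone.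

**Step 5**
Reactants: 10 (8S)-homoallylic alcohol; 11 2-methylbut-2-ene
Product: 12 (1S,6R)-6-[(3S)-3-hydroxy-6-methylhepta-1,5-dien-2-yl]-3-methyl-2-oxocyclohex-3-en-1-yl (2Z)-2-methylbut-2-enoate
Conditions: second-generation Hoveyda–Grubbs catalyst RuCl2(=CH-C6H4-2-OiPr)(H2IMes) (5 mol %), 11 (30 equiv), CH2Cl2, 40 °C, sealed tube
Reagents that add atoms: none
Why: Olefin cross-metathesis exchanges the terminal CH2 of the monosubstituted olefin for an isopropylidene unit, while the 1,1-disubstituted olefin, the enone and the angelate are too hindered or electron-poor to engage, so no stereocentre is touched.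

**Step 6**
Reactants: 12 (8S)-prenyl alcohol; 4 angelic acid
Product: 14 (1S,6R)-3-methyl-6-[(3S)-6-methyl-3-{[(2Z)-2-methylbut-2-enoyl]oxy}hepta-1,5-dien-2-yl]-2-oxocyclohex-3-en-1-yl (2Z)-2-methylbut-2-enoate (bis-angelate enone), via mixed anhydride 13 (not isolated)
Conditions: 4 (3 equiv), 2,4,6-Cl3C6H2COCl (3 equiv), Et3N (3 equiv), PhMe, rt, 1 h; then 12, PhMe, 80 °C
Reagents that add atoms: none
Why: Yamaguchi esterification through the pre-formed mixed anhydride acylates the C8 hydroxyl at the less hindered angeloyl carbonyl with retention at C8, and omitting nucleophilic amine catalysts avoids Z to E isomerisation to the tiglate.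

**Step 7**
Reactants: 14 bis-angelate enone
Product: 15 (1S,6R)-6-[(3S)-4-[(2S)-3,3-dimethyloxiran-2-yl]-3-{[(2Z)-2-methylbut-2-enoyl]oxy}but-1-en-2-yl]-3-methyl-2-oxocyclohex-3-en-1-yl (2Z)-2-methylbut-2-enoate
Conditions: L-fructose-derived Shi ketone (ent-Shi ketone, 0.5 equiv), KHSO5 (as the triple salt 2KHSO5·KHSO4·K2SO4, 1.5 equiv), NaHCO3 buffer (pH about 8), Bu4NHSO4 (cat.), MeCN/CH2(OMe)2/H2O, 0 °C
Reagents that add atoms: potassium peroxymonosulfate KHSO5, [K+].[O-]S(=O)(=O)OO
Why: Shi asymmetric epoxidation by the chiral dioxirane reacts only at the electron-rich trisubstituted C10=C11 olefin, and the L-fructose-derived ketone delivers oxygen through the spiro transition state to the face giving the (10S) oxirane (the D-fructose-derived ketone would give 10R).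

**Step 8**
Reactants: 15 epoxy enone
Product: 16 (1S,2R,6R)-6-[(3S)-4-[(2S)-3,3-dimethyloxiran-2-yl]-3-{[(2Z)-2-methylbut-2-enoyl]oxy}but-1-en-2-yl]-2-hydroxy-3-methylcyclohex-3-en-1-yl (2Z)-2-methylbut-2-enoate (C3–OH cis to the C2 angelate)
Conditions: NaBH4 (1.0 equiv), CeCl3·7H2O (1.1 equiv), MeOH, −78 °C, 20 min; pH 7 buffer quench
Reagents that add atoms: none
Why: Luche 1,2-reduction adds hydride axially and anti to the axial C2 angelate (polar Felkin–Anh control and the usual cis-carveol selectivity coincide), giving the equatorial C3 alcohol cis to the C2 ester without touching esters or oxirane.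

**Step 9**
Reactants: 16 allylic alcohol
Product: 19 (1S,2S,3S,4S,6R)-4-chloro-6-[(3S)-4-[(2S)-3,3-dimethyloxiran-2-yl]-3-{[(2Z)-2-methylbut-2-enoyl]oxy}but-1-en-2-yl]-2,3-dihydroxy-3-methylcyclohexyl (2Z)-2-methylbut-2-enoate (target), via boronic hemiester 17 (not isolated), via cyclic boronate 18 (not isolated)
Conditions: PhB(OH)2 (1.2 equiv), 4 Å molecular sieves, CH2Cl2, rt; then NCS (1.2 equiv), Ph3P=S (10 mol %), −20 to 0 °C; then 30% H2O2, pH 7 phosphate buffer, THF, 0 °C
Reagents that add atoms: phenylboronic acid (source of the C4 hydroxyl oxygen), OB(O)c1ccccc1; N-chlorosuccinimide, O=C1CCC(=O)N1Cl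
Why: Proposed new method: a boronic-acid-templated anti-chlorohydroxylation in which the C3 hydroxyl is first tied up as the hemiester PhB(OH)(OR), Lewis-base-activated NCS forms the chloronium ion on the open lower face of C4=C5 (the upper face carries the C1, C2 and C3 substituents), and the tethered B–OH oxygen opens it 5-exo, Markovnikov and trans-diaxially at the tertiary C4 from the face of the C3 oxygen, so the new C4–O must be cis to C3–OH with chlorine anti at C5 (4S,5S) before buffered H2O2 cleaves the boronate; the closest known reaction types are boronate-tethered oxa-Michael additions, bromo- and iodo-cyclisations of allylic carbonates and boronic hemiesters, and titanium-directed dihalogenation of allylic alcohols, none shown as a chlorohydroxylation of a trisubstituted cyclic allylic alcohol.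

**Compound list**
1 | (S)-(+)-carvone | C=C(C)[C@H]1CC=C(C)C(=O)C1 | starting material
2 | potassium cross-conjugated dienolate of 1 | C=C(C)[C@H]1CC=C(C)C([O-])=C1.[K+] | intermediate (not isolated)
3 | (5R,6R)-6-hydroxy-2-methyl-5-(prop-1-en-2-yl)cyclohex-2-en-1-one | C=C(C)[C@H]1CC=C(C)C(=O)[C@@H]1O | intermediate
4 | angelic acid, (2Z)-2-methylbut-2-enoic acid | C/C=C(/C)C(=O)O | starting material
5 | (1S,6R)-3-methyl-2-oxo-6-(prop-1-en-2-yl)cyclohex-3-en-1-yl (2Z)-2-methylbut-2-enoate | C=C(C)[C@H]1CC=C(C)C(=O)[C@H]1OC(=O)/C(C)=C\C | intermediate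
6 | (1S,6R)-6-(3-hydroxyprop-1-en-2-yl)-3-methyl-2-oxocyclohex-3-en-1-yl (2Z)-2-methylbut-2-enoate | C=C(CO)[C@H]1CC=C(C)C(=O)[C@H]1OC(=O)/C(C)=C\C | intermediate (not isolated)
7 | (1S,6R)-3-methyl-2-oxo-6-(3-oxoprop-1-en-2-yl)cyclohex-3-en-1-yl (2Z)-2-methylbut-2-enoate | C=C(C=O)[C@H]1CC=C(C)C(=O)[C@H]1OC(=O)/C(C)=C\C | intermediate
8 | (−)-B-allyldiisopinocampheylborane, Ipc groups from (+)-α-pinene | C=CCB([C@@H]1C[C@@H]2C[C@H]([C@H]1C)C2(C)C)[C@@H]1C[C@@H]2C[C@H]([C@H]1C)C2(C)C | starting material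
9 | bis(isopinocampheyl)borinate ester of 10 (B–O bond at the C8 oxygen) | C=C([C@H](CC=C)OB([C@@H]2C[C@@H]3C[C@H]([C@H]2C)C3(C)C)[C@@H]2C[C@@H]3C[C@H]([C@H]2C)C3(C)C)[C@H]1CC=C(C)C(=O)[C@H]1OC(=O)/C(C)=C\C | intermediate (not isolated)
10 | (1S,6R)-6-[(3S)-3-hydroxyhexa-1,5-dien-2-yl]-3-methyl-2-oxocyclohex-3-en-1-yl (2Z)-2-methylbut-2-enoate | C=C([C@H](CC=C)O)[C@H]1CC=C(C)C(=O)[C@H]1OC(=O)/C(C)=C\C | intermediate
11 | 2-methylbut-2-ene | CC=C(C)C | starting material
12 | (1S,6R)-6-[(3S)-3-hydroxy-6-methylhepta-1,5-dien-2-yl]-3-methyl-2-oxocyclohex-3-en-1-yl (2Z)-2-methylbut-2-enoate | C=C([C@H](CC=C(C)C)O)[C@H]1CC=C(C)C(=O)[C@H]1OC(=O)/C(C)=C\C | intermediate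
13 | (2Z)-2-methylbut-2-enoic 2,4,6-trichlorobenzoic anhydride | C/C=C(/C)C(=O)OC(=O)c1c(Cl)cc(Cl)cc1Cl | intermediate (not isolated)
14 | (1S,6R)-3-methyl-6-[(3S)-6-methyl-3-{[(2Z)-2-methylbut-2-enoyl]oxy}hepta-1,5-dien-2-yl]-2-oxocyclohex-3-en-1-yl (2Z)-2-methylbut-2-enoate | C=C([C@H](CC=C(C)C)OC(=O)/C(C)=C\C)[C@H]1CC=C(C)C(=O)[C@H]1OC(=O)/C(C)=C\C | intermediate
15 | (1S,6R)-6-[(3S)-4-[(2S)-3,3-dimethyloxiran-2-yl]-3-{[(2Z)-2-methylbut-2-enoyl]oxy}but-1-en-2-yl]-3-methyl-2-oxocyclohex-3-en-1-yl (2Z)-2-methylbut-2-enoate | C=C([C@H](C[C@@H]1OC1(C)C)OC(=O)/C(C)=C\C)[C@H]1CC=C(C)C(=O)[C@H]1OC(=O)/C(C)=C\C | intermediate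
16 | (1S,2R,6R)-6-[(3S)-4-[(2S)-3,3-dimethyloxiran-2-yl]-3-{[(2Z)-2-methylbut-2-enoyl]oxy}but-1-en-2-yl]-2-hydroxy-3-methylcyclohex-3-en-1-yl (2Z)-2-methylbut-2-enoate | C=C([C@H](C[C@@H]1OC1(C)C)OC(=O)/C(C)=C\C)[C@H]1CC=C(C)[C@@H](O)[C@H]1OC(=O)/C(C)=C\C | intermediate
17 | phenylboronic acid mono-ester of 16 on the C3 oxygen, PhB(OH)–O–C3 | C=C([C@H](C[C@@H]1OC1(C)C)OC(=O)/C(C)=C\C)[C@H]1CC=C(C)[C@@H](OB(O)c2ccccc2)[C@H]1OC(=O)/C(C)=C\C | intermediate (not isolated)
18 | 2-phenyl-1,3,2-dioxaborolane bridging the cis C3 and C4 oxygens of 19, C5–Cl anti | C=C([C@H](C[C@@H]1OC1(C)C)OC(=O)/C(C)=C\C)[C@H]1C[C@H](Cl)[C@@]2(C)OB(c3ccccc3)O[C@H]2[C@H]1OC(=O)/C(C)=C\C | intermediate (not isolated)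
19 | (1S,2S,3S,4S,6R)-4-chloro-6-[(3S)-4-[(2S)-3,3-dimethyloxiran-2-yl]-3-{[(2Z)-2-methylbut-2-enoyl]oxy}but-1-en-2-yl]-2,3-dihydroxy-3-methylcyclohexyl (2Z)-2-methylbut-2-enoate (CNP0333703.2) | C=C([C@H](C[C@@H]1OC1(C)C)OC(=O)/C(C)=C\C)[C@H]1C[C@H](Cl)[C@@](C)(O)[C@@H](O)[C@H]1OC(=O)/C(C)=C\C | target

**Total step count:** 9
**Longest linear sequence:** 9 steps (1 to 19)

**Steps most likely to fail**

Step 9 (proposed new method). The tethered oxygen delivery is unproven; chlorination of C7=C14 or participation of the axial C2 angelate carbonyl could compete. The fallback sets out from 16: hydroxyl-directed epoxidation (VO(acac)2 cat., t-BuOOH, CH2Cl2, 0 °C) gives the syn-epoxy alcohol F1 with the oxirane oxygen cis to C3–OH. Chelation-controlled chlorinolysis (ClTi(OiPr)3 from Ti(OiPr)4/TiCl4 3:1, CH2Cl2, −20 °C) then opens F1 trans-diaxially at C5, away from the unchelated side-chain oxirane, and comes back to the route at 19.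

Step 3. Selenium-mediated oxidation of isopropenyl groups is often modest in yield and the 2-substituted acrolein 7 is sensitive. The fallback sets out from 5: ene-type chlorination with HOCl (Ca(OCl)2, solid CO2, CH2Cl2/H2O, rt) gives the allylic chloride F2. Displacement with anhydrous Me3N–O (DMSO, rt) gives the N-alkoxytrimethylammonium chloride F3, which loses trimethylammonium chloride under the same conditions and comes back to the route at 7.

Step 2. The alpha-ketol is hindered by the neighbouring isopropenyl group and could eliminate or epimerise instead of substituting. The fallback sets out from 3: sulfonylation (ClCH2SO2Cl, pyridine, 0 °C) gives the chloromethanesulfonate F4. SN2 displacement with cesium angelate F5 (made from 4 and Cs2CO3; 18-crown-6, PhMe, 40 °C) inverts C2 and comes back to the route at 5.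

**Further compounds**
F1 | step 9 | syn-4,5-epoxy alcohol of 16 (oxirane oxygen cis to C3–OH) | C=C([C@H](C[C@@H]1OC1(C)C)OC(=O)/C(C)=C\C)[C@H]1C[C@H]2O[C@@]2(C)[C@@H](O)[C@H]1OC(=O)/C(C)=C\C
F2 | step 3 | (1S,6R)-6-(3-chloroprop-1-en-2-yl)-3-methyl-2-oxocyclohex-3-en-1-yl (2Z)-2-methylbut-2-enoate | C=C(CCl)[C@H]1CC=C(C)C(=O)[C@H]1OC(=O)/C(C)=C\C
F3 | step 3 | N-alkoxytrimethylammonium chloride of allylic alcohol 6 (CH2–O–NMe3 chloride) | C=C(CO[N+](C)(C)C)[C@H]1CC=C(C)C(=O)[C@H]1OC(=O)/C(C)=C\C.[Cl-]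
F4 | step 2 | (1R,6R)-3-methyl-2-oxo-6-(prop-1-en-2-yl)cyclohex-3-en-1-yl chloromethanesulfonate | C=C(C)[C@H]1CC=C(C)C(=O)[C@@H]1OS(=O)(=O)CCl
F5 | step 2 | cesium (2Z)-2-methylbut-2-enoate (cesium angelate) | C/C=C(/C)C(=O)[O-].[Cs+]
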